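**Plan**
- Retrosynthesis: the five hydroxyl groups go back to ethers and the isobutyryl C=O to a silyl-protected carbinol. The central ring (C1 acyl carbon; C2, C4, C6 oxygenated; C3, C5 arm-bearing) is then cut at C1–C6, C2–C3 and C5–C6 into a 3-ethoxy-2,4-bis(pyranonylmethyl)cyclobutenone (C3–C4–C5 plus C6) and a siloxyalkyne (C1, C2).
- Enabling feature: the benzene ring alternates oxygen on C2, C4, C6 with carbon on C1, C3, C5, and the two pyranonylmethyl arms on C3 and C5 are identical. A 3-alkoxycyclobutenone and an O-substituted alkyne deliver this pattern in one annulation, and the cyclobutenone itself comes from two molecules of one ynol ether.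
- The ynol ether is cut at its propargylic C–C bond into a 3-(bromomethyl)-4-methoxypyranone and ethoxyacetylene; the pyranone ring comes from γ-acylation and lactonization of a β-keto ester.
- Forward: pyranone ring (step 1), arm ynol ether (steps 2–6), cyclobutenone ring (step 7), siloxyalkyne in a side branch (steps 8–9), benzene ring (step 10), then capping, carbinol oxidation and global dealkylation (steps 11–14).
- Stereochemistry: the target is achiral. The transient centres (ring carbon of the cyclobutenone, carbinol carbon) are racemic and are erased by aromatization and oxidation.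

Key step: step 10

Remark: the target has no stereocentre, so every chiral intermediate is used as a racemate or stereoisomer mixture; all of them converge on one achiral product.
Abbreviation: Pyr = 6-ethyl-4-methoxy-5-methyl-2-oxo-2H-pyran-3-yl; PyrCH2 is the arm.

**Step 1**
Reactants: 1 methyl 3-oxopentanoate; 2 N-methoxy-N-methylpropanamide
Product: 4 6-ethyl-4-hydroxy-5-methyl-2H-pyran-2-one, via methyl 4-methyl-3,5-dioxoheptanoate 3 (not isolated)
Conditions: NaH, THF, 0 °C; n-BuLi, 0 °C; 2, −78 → 0 °C; aq. HCl; crude, DBU, PhMe, 90 °C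
Reagents that add atoms: none
Why: The γ-carbon of the β-keto ester dianion is its most nucleophilic site and is acylated by the Weinreb amide (Claisen-type γ-acylation), and the 3,5-dioxo ester then lactonizes through its C5 enol oxygen with loss of methanol, the standard triketide route to 4-hydroxy-2-pyranones.

**Step 2**
Reactants: 4 6-ethyl-4-hydroxy-5-methyl-2H-pyran-2-one
Product: 5 6-ethyl-4-methoxy-5-methyl-2H-pyran-2-one
Conditions: Me2SO4, K2CO3, acetone, reflux
Reagents that add atoms: dimethyl sulfate, COS(=O)(=O)OC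
Why: Williamson-type O-alkylation of the vinylogous acid with a hard methylating agent should go at the C4 oxygen and mask the acidic enol for the organometallic and ketene steps.

**Step 3**
Reactants: 5 6-ethyl-4-methoxy-5-methyl-2H-pyran-2-one
Product: 6 3-bromo-6-ethyl-4-methoxy-5-methyl-2H-pyran-2-one
Conditions: NBS, MeCN, rt, dark
Reagents that add atoms: N-bromosuccinimide, O=C1CCC(=O)N1Br
Why: C3 is the only ring CH and the nucleophilic β-carbon of the enol ether, so ionic bromination (electrophilic substitution) should occur there and not on the alkyl groups.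

**Step 4**
Reactants: 6 3-bromo-6-ethyl-4-methoxy-5-methyl-2H-pyran-2-one
Product: 7 6-ethyl-3-(hydroxymethyl)-4-methoxy-5-methyl-2H-pyran-2-one
Conditions: Bu3SnCH2OH, Pd(PPh3)4 (cat.), dioxane, 90 °C
Reagents that add atoms: (tributylstannyl)methanol, CCCC[Sn](CCCC)(CCCC)CO
Why: Stille coupling of the α-bromo enoate-type vinylic bromide transfers the hydroxymethyl group under neutral conditions that leave the methoxypyranone untouched.

**Step 5**
Reactants: 7 6-ethyl-3-(hydroxymethyl)-4-methoxy-5-methyl-2H-pyran-2-one
Product: 8 3-(bromomethyl)-6-ethyl-4-methoxy-5-methyl-2H-pyran-2-one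
Conditions: CBr4, PPh3, CH2Cl2, 0 °C
Reagents that add atoms: carbon tetrabromide, BrC(Br)(Br)Br
Why: The Appel reaction converts the primary allylic-type alcohol into the bromide under neutral conditions without touching the vinylogous ester.

**Step 6**
Reactants: 8 3-(bromomethyl)-6-ethyl-4-methoxy-5-methyl-2H-pyran-2-one; 9 ethoxyacetylene
Product: 12 3-(3-ethoxyprop-2-yn-1-yl)-6-ethyl-4-methoxy-5-methyl-2H-pyran-2-one, via lithium ethoxyacetylide 10 (not isolated), via (ethoxyethynyl)zinc chloride 11 (not isolated)
Conditions: 9, n-BuLi, THF, −78 °C; ZnCl2, −78 → 0 °C; 8, PdCl2(DPEphos) (cat.; DPEphos = bis(2-diphenylphosphinophenyl) ether), THF, 0 °C → rt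
Reagents that add atoms: none
Why: In this Negishi sp–sp3 coupling the non-basic alkynylzinc chloride tolerates the lactone, and oxidative addition of the activated allylic C–Br bond to zerovalent palladium followed by reductive elimination at the unhindered CH2 terminus should install the ethoxyethynyl group without SN2′ attack at the fully substituted C4.

**Step 7**
Reactants: 12 3-(3-ethoxyprop-2-yn-1-yl)-6-ethyl-4-methoxy-5-methyl-2H-pyran-2-one (two molecules)
Product: 14 3-ethoxy-2,4-bis(PyrCH2)cyclobut-2-en-1-one (racemic), via arm ketene 13 (not isolated)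
Conditions: PhMe (about 1 M), 115 °C, sealed tube
Reagents that add atoms: none
Why: Above about 100 °C a 1-ethoxyalkyne loses ethene by a retro-ene reaction and the resulting aldoketene is trapped by a second molecule of the ynol ether in a polarity-controlled [2+2] cycloaddition (the known thermal dimerization of 1-ethoxyalkynes to 3-ethoxy-2,4-dialkylcyclobutenones), so one ynol ether supplies the whole four-carbon unit; the new ring stereocentre is racemic and later becomes aromatic.

**Step 8**
Reactants: 15 ethyl 2-hydroxy-3-methylbutanoate (racemic)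
Product: 16 ethyl 2-(tert-butyldimethylsilyloxy)-3-methylbutanoate (racemic)
Conditions: TBSCl, imidazole, DMF, rt
Reagents that add atoms: tert-butyldimethylsilyl chloride, CC(C)(C)[Si](C)(C)Cl
Why: Standard silylation protects the secondary alcohol so that the ester can be taken through the strongly basic homologation.

**Step 9**
Reactants: 16 ethyl 2-(tert-butyldimethylsilyloxy)-3-methylbutanoate
Product: 19 3-(tert-butyldimethylsilyloxy)-4-methyl-1-(triisopropylsilyloxy)pent-1-yne (racemic), via lithium dibromoenolate 17 (not isolated), via lithium ynolate 18 (not isolated)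
Conditions: CH2Br2, LiTMP (lithium 2,2,6,6-tetramethylpiperidide), THF, −78 °C; n-BuLi, −78 → 0 °C; TIPSCl, −78 °C → rt
Reagents that add atoms: dibromomethane, BrCBr; triisopropylsilyl chloride, CC(C)[Si](Cl)(C(C)C)C(C)C
Why: In this Kowalski ynolate synthesis LiCHBr2 adds to the ester, bromine–lithium exchange on the dibromoenolate triggers a 1,2-shift of the silyloxyalkyl group to the ynolate, and the bulky silyl chloride reacts at oxygen to give the siloxyalkyne; the carbinol centre stays racemic, which is of no consequence.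

**Step 10**
Reactants: 14 3-ethoxy-2,4-bis(PyrCH2)cyclobut-2-en-1-one; 19 3-(tert-butyldimethylsilyloxy)-4-methyl-1-(triisopropylsilyloxy)pent-1-yne
Product: 24 6-[1-(tert-butyldimethylsilyloxy)-2-methylpropyl]-3-ethoxy-2,4-bis(PyrCH2)-5-(triisopropylsilyloxy)phenol (racemic), via vinylketene 20 (not isolated), via 4-vinylcyclobutenone 21 (not isolated), via dienylketene 22 (not isolated), via cyclohexa-2,4-dienone 23 (not isolated)
Conditions: 19 (1.5 equiv), PhMe, 110 → 135 °C, sealed tube
Reagents that add atoms: none
Why: Heating reversibly opens 14 by 4π-electrocyclic cleavage of its C(=O)–C4 bond to vinylketene 20, whose ketene C=C adds the siloxyalkyne in a [2+2] cycloaddition to give 21; this second cyclobutenone opens to dienylketene 22, which closes to cyclohexadienone 23 and tautomerizes to the phenol, the whole being the siloxyalkyne form of the Danheiser benzannulation. The benzene ring is closed by a thermal disrotatory 6π-electrocyclization between the ketene carbon (C6) and C5, after the intermolecular [2+2] has made C1–C6 and C2–C3. No stereocentre is created: the ring centre of 14 becomes aromatic and the racemic carbinol centre of 19 is only carried along. The step needs one regiochemistry in the ketene–alkyne addition, and the siloxy group secures it by making the carbinol-bearing alkyne carbon the nucleophile that bonds to the electrophilic ketene carbon, so the acyl precursor lands between the new phenol and the silyloxy group. It also needs the vinylketene to be trapped faster than it recloses or dimerizes, which the excess of alkyne and the absence of any better ketenophile (both pyranones are electron-rich and fully substituted) should ensure.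

**Step 11**
Reactants: 24 the benzannulation phenol
Product: 27 2-[1-(tert-butyldimethylsilyloxy)-2-methylpropyl]-5-ethoxy-1,3-dimethoxy-4,6-bis(PyrCH2)benzene (racemic), via monomethyl ether 25 (not isolated), via desilylated phenol 26 (not isolated)
Conditions: MeI (excess), K2CO3, DMF, rt; then TBAF (Bu4NF), 0 °C → rt, same flask
Reagents that add atoms: iodomethane, CI
Why: The free phenol is O-methylated first (Williamson), then fluoride cleaves the aryl O–Si bond much faster than the hindered secondary alkyl O–Si bond and the phenoxide is methylated as it forms, so no phenoxide ortho to the benzylic silyloxy group, which could expel it as a quinone methide, accumulates.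

**Step 12**
Reactants: 27 the dimethyl ether
Product: 28 1-[4-ethoxy-2,6-dimethoxy-3,5-bis(PyrCH2)phenyl]-2-methylpropan-1-ol (racemic)
Conditions: TBAF, AcOH (1:1), THF, 45 °C
Reagents that add atoms: none
Why: Buffered fluoride desilylation removes the remaining TBS ether near neutrality, avoiding acid that would ionize the trialkoxybenzylic alcohol and base that could open the pyranones.

**Step 13**
Reactants: 28 the benzylic alcohol
Product: 29 1-[4-ethoxy-2,6-dimethoxy-3,5-bis(PyrCH2)phenyl]-2-methylpropan-1-one
Conditions: Dess–Martin periodinane, pyridine, CH2Cl2, 0 °C → rt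
Reagents that add atoms: none
Why: Dess–Martin oxidation of the hindered secondary alcohol runs through the alkoxyperiodinane and needs no alignment of the benzylic C–H with the ring, and with all phenols capped no quinone-type over-oxidation is open.

**Step 14**
Reactants: 29 the pentaether ketone
Product: 30 3,3'-{[2,4,6-trihydroxy-5-(2-methylpropanoyl)-1,3-phenylene]bis(methylene)}bis(6-ethyl-4-hydroxy-5-methyl-2H-pyran-2-one), the target
Conditions: BBr3 (excess), CH2Cl2, −78 → 0 °C; then H2O
Reagents that add atoms: none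
Why: In this BBr3 ether cleavage chelation to the ketone speeds loss of the two ortho methyl groups, the twisted di-ortho-substituted ethoxy group and the two vinylogous methyl esters of the pyranones are dealkylated by bromide attack on their boron complexes, and aqueous work-up should release the five hydroxyl groups of the achiral target.

**Compound list**
1 | methyl 3-oxopentanoate | CCC(=O)CC(=O)OC | starting material
2 | N-methoxy-N-methylpropanamide | CCC(=O)N(C)OC | starting material
3 | methyl 4-methyl-3,5-dioxoheptanoate (racemic, not isolated) | CCC(=O)C(C)C(=O)CC(=O)OC | intermediate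
4 | 6-ethyl-4-hydroxy-5-methyl-2H-pyran-2-one | CCc1oc(=O)cc(O)c1C | intermediate
5 | 6-ethyl-4-methoxy-5-methyl-2H-pyran-2-one | CCc1oc(=O)cc(OC)c1C | intermediate
6 | 3-bromo-6-ethyl-4-methoxy-5-methyl-2H-pyran-2-one | CCc1oc(=O)c(Br)c(OC)c1C | intermediate
7 | 6-ethyl-3-(hydroxymethyl)-4-methoxy-5-methyl-2H-pyran-2-one | CCc1oc(=O)c(CO)c(OC)c1C | intermediate
8 | 3-(bromomethyl)-6-ethyl-4-methoxy-5-methyl-2H-pyran-2-one | CCc1oc(=O)c(CBr)c(OC)c1C | intermediate
9 | ethoxyacetylene (ethoxyethyne) | C#COCC | starting material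
10 | lithium ethoxyacetylide (not isolated) | [Li+].[C-]#COCC | intermediate
11 | (ethoxyethynyl)zinc chloride (not isolated) | CCOC#C[Zn]Cl | intermediate
12 | 3-(3-ethoxyprop-2-yn-1-yl)-6-ethyl-4-methoxy-5-methyl-2H-pyran-2-one | CCOC#CCc1c(OC)c(C)c(CC)oc1=O | intermediate
13 | 3-(Pyr)prop-1-en-1-one, the arm ketene (not isolated) | O=C=CCc1c(OC)c(C)c(CC)oc1=O | intermediate
14 | 3-ethoxy-2,4-bis(PyrCH2)cyclobut-2-en-1-one (racemic) | CCOC1=C(Cc2c(OC)c(C)c(CC)oc2=O)C(=O)C1Cc1c(OC)c(C)c(CC)oc1=O | intermediate
15 | ethyl 2-hydroxy-3-methylbutanoate (racemic) | CCOC(=O)C(O)C(C)C | starting material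
16 | ethyl 2-(tert-butyldimethylsilyloxy)-3-methylbutanoate (racemic) | CCOC(=O)C(O[Si](C)(C)C(C)(C)C)C(C)C | intermediate
17 | lithium enolate of 1,1-dibromo-3-(tert-butyldimethylsilyloxy)-4-methylpentan-2-one (not isolated) | CC(C)C(O[Si](C)(C)C(C)(C)C)C([O-])=C(Br)Br.[Li+] | intermediate
18 | lithium 3-(tert-butyldimethylsilyloxy)-4-methylpent-1-yn-1-olate (not isolated) | CC(C)C(O[Si](C)(C)C(C)(C)C)C#C[O-].[Li+] | intermediate
19 | 3-(tert-butyldimethylsilyloxy)-4-methyl-1-(triisopropylsilyloxy)pent-1-yne (racemic) | CC(C)C(O[Si](C)(C)C(C)(C)C)C#CO[Si](C(C)C)(C(C)C)C(C)C | intermediate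
20 | 3-ethoxy-2,4-bis(PyrCH2)-substituted vinylketene, 3-ethoxy-5-(Pyr)-2-(PyrCH2)penta-1,3-dien-1-one (not isolated) | CCOC(=CCc1c(OC)c(C)c(CC)oc1=O)C(=C=O)Cc1c(OC)c(C)c(CC)oc1=O | intermediate
21 | 2-[1-(tert-butyldimethylsilyloxy)-2-methylpropyl]-4-[1-ethoxy-3-(Pyr)prop-1-enyl]-4-(PyrCH2)-3-(triisopropylsilyloxy)cyclobut-2-en-1-one (stereoisomer mixture, not isolated) | CCOC(=CCc1c(OC)c(C)c(CC)oc1=O)C1(Cc2c(OC)c(C)c(CC)oc2=O)C(=O)C(C(O[Si](C)(C)C(C)(C)C)C(C)C)=C1O[Si](C(C)C)(C(C)C)C(C)C | intermediate
22 | dienylketene from ring opening of 21 (not isolated) | CCOC(=CCc1c(OC)c(C)c(CC)oc1=O)C(Cc1c(OC)c(C)c(CC)oc1=O)=C(O[Si](C(C)C)(C(C)C)C(C)C)C(=C=O)C(O[Si](C)(C)C(C)(C)C)C(C)C | intermediate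
23 | 2-[1-(tert-butyldimethylsilyloxy)-2-methylpropyl]-5-ethoxy-4,6-bis(PyrCH2)-3-(triisopropylsilyloxy)cyclohexa-2,4-dien-1-one (stereoisomer mixture, not isolated) | CCOC1=C(Cc2c(OC)c(C)c(CC)oc2=O)C(O[Si](C(C)C)(C(C)C)C(C)C)=C(C(O[Si](C)(C)C(C)(C)C)C(C)C)C(=O)C1Cc1c(OC)c(C)c(CC)oc1=O | intermediate
24 | 6-[1-(tert-butyldimethylsilyloxy)-2-methylpropyl]-3-ethoxy-2,4-bis(PyrCH2)-5-(triisopropylsilyloxy)phenol (racemic) | CCOc1c(Cc2c(OC)c(C)c(CC)oc2=O)c(O)c(C(O[Si](C)(C)C(C)(C)C)C(C)C)c(O[Si](C(C)C)(C(C)C)C(C)C)c1Cc1c(OC)c(C)c(CC)oc1=O | intermediate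
25 | methyl ether of 24 at the phenol oxygen, triisopropylsilyl ether retained (racemic, not isolated) | CCOc1c(Cc2c(OC)c(C)c(CC)oc2=O)c(OC)c(C(O[Si](C)(C)C(C)(C)C)C(C)C)c(O[Si](C(C)C)(C(C)C)C(C)C)c1Cc1c(OC)c(C)c(CC)oc1=O | intermediate
26 | 2-[1-(tert-butyldimethylsilyloxy)-2-methylpropyl]-5-ethoxy-3-methoxy-4,6-bis(PyrCH2)phenol, formed as its tetrabutylammonium phenoxide (racemic, not isolated) | CCOc1c(Cc2c(OC)c(C)c(CC)oc2=O)c(OC)c(C(O[Si](C)(C)C(C)(C)C)C(C)C)c(O)c1Cc1c(OC)c(C)c(CC)oc1=O | intermediate
27 | 2-[1-(tert-butyldimethylsilyloxy)-2-methylpropyl]-5-ethoxy-1,3-dimethoxy-4,6-bis(PyrCH2)benzene (racemic) | CCOc1c(Cc2c(OC)c(C)c(CC)oc2=O)c(OC)c(C(O[Si](C)(C)C(C)(C)C)C(C)C)c(OC)c1Cc1c(OC)c(C)c(CC)oc1=O | intermediate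
28 | 1-[4-ethoxy-2,6-dimethoxy-3,5-bis(PyrCH2)phenyl]-2-methylpropan-1-ol (racemic) | CCOc1c(Cc2c(OC)c(C)c(CC)oc2=O)c(OC)c(C(O)C(C)C)c(OC)c1Cc1c(OC)c(C)c(CC)oc1=O | intermediate
29 | 1-[4-ethoxy-2,6-dimethoxy-3,5-bis(PyrCH2)phenyl]-2-methylpropan-1-one | CCOc1c(Cc2c(OC)c(C)c(CC)oc2=O)c(OC)c(C(=O)C(C)C)c(OC)c1Cc1c(OC)c(C)c(CC)oc1=O | intermediate
30 | 3,3'-{[2,4,6-trihydroxy-5-(2-methylpropanoyl)-1,3-phenylene]bis(methylene)}bis(6-ethyl-4-hydroxy-5-methyl-2H-pyran-2-one), achiral | CCc1oc(=O)c(Cc2c(O)c(Cc3c(O)c(C)c(CC)oc3=O)c(O)c(C(=O)C(C)C)c2O)c(O)c1C | target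

**Step count**
Total: 14 steps. Longest linear sequence: 12 steps (steps 1–7 and 10–14, from methyl 3-oxopentanoate); steps 8–9 form the side branch.

**Steps most likely to fail**

Step 10. The donor-stabilized 3-ethoxycyclobutenone may open sluggishly, and capture of the fully substituted ketene terminus by an alkyne bearing a branched silyloxyalkyl group may be slower than ketene dimerization or decomposition. The fallback keeps the three ring bonds but brings in the acyl carbon afterwards. It sets out from cyclobutenone 14 and ethoxyacetylene 9. Heating the two (PhMe, 90 °C, sealed tube), the classical unhindered alkoxyalkyne version of the annulation, should give 3,5-diethoxy-2,4-bis(PyrCH2)phenol F1, whose one free ring position lies between the hydroxyl and an ethoxy group. Friedel–Crafts acylation at that position with isobutyryl chloride and TiCl4 (CH2Cl2, −20 °C) should give 1-[2,4-diethoxy-6-hydroxy-3,5-bis(PyrCH2)phenyl]-2-methylpropan-1-one F2. BBr3 cleavage of its two ethyl and two methyl ethers comes back to the route at target 30.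

Step 7. At the temperature needed for the retro-ene step the product cyclobutenone can itself open and be intercepted by unreacted ynol ether (over-annulation to a phenol), and the ketene can be lost to capture by the neighbouring pyranone methoxy oxygen. The fallback makes the ketene at room temperature from an acid chloride. It sets out from bromide 6: Negishi coupling with BrZnCH2CH2CO2tBu (Pd(PPh3)4, THF, 50 °C) should give tert-butyl 3-(Pyr)propanoate F3. Trifluoroacetic acid should free 3-(Pyr)propanoic acid F4, and oxalyl chloride with catalytic DMF should give 3-(Pyr)propanoyl chloride F5. Slow addition of Et3N to F5 and one equivalent of ynol ether 12 in CH2Cl2 at rt generates ketene 13 in the presence of its trap and comes back to the route at cyclobutenone 14.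

Step 14. Five ethers must fall in one Lewis-acid event; the hindered ethoxy group may lag, and prolonged exposure may cut the aryl–CH2–pyranone bridges by retro-Friedel–Crafts scission. The fallback splits the unmasking into two stages of different mechanism, setting out from ketone 29. SN2 demethylation with NaSEt in DMF at 100 °C should remove the four activated methyl groups (two vinylogous esters, two ethers ortho to the ketone) under basic conditions and give 3,3'-{[2-ethoxy-4,6-dihydroxy-5-(2-methylpropanoyl)-1,3-phenylene]bis(methylene)}bis(6-ethyl-4-hydroxy-5-methyl-2H-pyran-2-one) F6. The single twisted ethyl ether is then cleaved with BCl3 and Bu4NI in CH2Cl2 at −78 → 0 °C, coming back to the route at target 30.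

**Further compounds**
F1 | step 10 | 3,5-diethoxy-2,4-bis(PyrCH2)phenol | CCOc1cc(O)c(Cc2c(OC)c(C)c(CC)oc2=O)c(OCC)c1Cc1c(OC)c(C)c(CC)oc1=O
F2 | step 10 | 1-[2,4-diethoxy-6-hydroxy-3,5-bis(PyrCH2)phenyl]-2-methylpropan-1-one | CCOc1c(C(=O)C(C)C)c(O)c(Cc2c(OC)c(C)c(CC)oc2=O)c(OCC)c1Cc1c(OC)c(C)c(CC)oc1=O
F3 | step 7 | tert-butyl 3-(6-ethyl-4-methoxy-5-methyl-2-oxo-2H-pyran-3-yl)propanoate | CC(C)(C)OC(=O)CCc1c(OC)c(C)c(CC)oc1=O
F4 | step 7 | 3-(6-ethyl-4-methoxy-5-methyl-2-oxo-2H-pyran-3-yl)propanoic acid | OC(=O)CCc1c(OC)c(C)c(CC)oc1=O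
F5 | step 7 | 3-(6-ethyl-4-methoxy-5-methyl-2-oxo-2H-pyran-3-yl)propanoyl chloride | ClC(=O)CCc1c(OC)c(C)c(CC)oc1=O
F6 | step 14 | 3,3'-{[2-ethoxy-4,6-dihydroxy-5-(2-methylpropanoyl)-1,3-phenylene]bis(methylene)}bis(6-ethyl-4-hydroxy-5-methyl-2H-pyran-2-one) | CCOc1c(Cc2c(O)c(C)c(CC)oc2=O)c(O)c(C(=O)C(C)C)c(O)c1Cc1c(O)c(C)c(CC)oc1=O
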